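## Structural features

The target is a flavone: a benzo-fused 4-pyranone (rings A and C) that carries the aryl ring B on C2 through the C2–C1' bond. It has no stereocentre, and the C2–C1' axis, flanked by two ortho substituents on ring B, is twisted but needs no configurational control. Ring A bears oxygen on C5, C6 and C7 (OH, OMe, OMe) and hydrogen on C8, the C5 hydroxyl being hydrogen-bonded to the C4 carbonyl. Ring B is pentasubstituted, with methoxy groups on C2', C3' and C4', a free hydroxyl on C6' and its only hydrogen on C5'. The pyranone is the fragile part: hot alkali opens it at C2 to a 1,3-diketone which, because both flanking arenes then carry an ortho hydroxyl, can close again in more than one way (Wessely–Moser-type scrambling); the electron-rich rings are also open to over-dealkylation by Lewis acids. The real difficulty is telling like oxygens apart: C6'–OH from C2'–OMe on the two ortho positions of ring B, and C5–OH from the five methyl ethers. The key step uses the fact that C6', C5', C4' and C3' (O, H, O, O) match a 1,3,4-trioxygenated vinylketene acetal, while C1' and C2' can come from an alkyne carrying the chromone on C1' and boron on C2' as a stand-in for oxygen, so the two ortho oxygens arrive in different chemical form.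

## Logic of the disconnections

**20 from 19.** No skeletal bond is cut; a benzyl group is put back on O6' and a methyl group on O5. The fully alkylated 19 is robust, and these are the only two ethers a boron trihalide can tell from the rest: the benzyl ether and the methyl ether peri to the C4 carbonyl. All handling of free phenols is thereby moved to the last step. The forward dealkylation must stop after the chelated C5 ether and must not benzylate ring B.

**19 from 16 by way of 18 and 17.** Backwards, the O2'–CH3 bond is cut (18), the C2'–O bond is exchanged for C2'–B (17), and the O6'–benzyl bond is cut (16). Boron on C2' and hydroxyl on C6' are different functional groups, so the ortho oxygens are differentiated by three routine operations. The forward steps require a boronate that survives benzylation, an oxidation that spares the pyranone, and methylation of a flanked phenol.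

**16 from 9 and 13.** The bonds C1'–C6' and C2'–C3' are cut, which removes the whole of ring B. The four carbons C3'–C6' with their oxygens and the C5' hydrogen become an open-chain diene, and C1'–C2' becomes an alkyne. A pentasubstituted benzene with two different ortho heteroatoms is thus reduced to a two-step diene and an alkynylchromone. The forward cycloaddition must be regioselective, must occur at the alkyne and not at C2=C3 of the pyranone, and must aromatize by loss of methanol.

**9 from 6 and 7, and 6 from 5.** The C(sp)–B bond is cut, then the terminal hydrogen is exchanged for silicon. Boron is introduced last because the alkynyl boronate is the most labile compound of the route; silicon protects the alkyne terminus through the earlier steps. This requires an acetylide formed without attack on the chromone, and isolation of 9 without water.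

**5 from 2 and 3 by way of 4.** The O1–C2 bond is cut (cyclodehydration), then the C2–C3 bond (Claisen condensation). This is the classical assembly of a 2-substituted chromone from an ortho-hydroxyacetophenone and an ester, and it brings in all three remaining carbons of the alkyne unit at once. The forward closure must proceed through the phenol onto the alkynyl ketone and not through the enol oxygen onto the alkyne.

**2 from 1.** The C4–C4a bond is cut, which leaves a commercial phenol that already holds all four oxygens of ring A. The arene has two equivalent positions ortho to the hydroxyl and a blocked para position, so the acylation can give only one product. The forward step must acylate on carbon and stop after one acyl group.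

**13 from 10 by way of 12.** Only O–Si and O–CH3 bonds are cut. All four carbons and three of the four oxygens of the diene are present in a β-keto ester. The forward steps require enol etherification toward the ester and γ-deprotonation with O-silylation.

## Other disconnections considered

Alternative 1: The cut is at both aryl–carbonyl bonds, C4–C4a and C2–C1', because ring B and the acyl arene of ring A are the same 6-oxy-2,3,4-trimethoxyphenyl unit. In the forward key step two molecules of 5-(benzyloxy)-1,2,3-trimethoxybenzene A1, the benzyl ether of 1, would be acylated by malonyl dichloride A2 with SnCl4 at low temperature to 1,3-bis[6-(benzyloxy)-2,3,4-trimethoxyphenyl]propane-1,3-dione A3 with no ring closed. Hydrogenolysis of both benzyl ethers of A3 and acid cyclodehydration would give 6'-hydroxy-5,6,7,2',3',4'-hexamethoxyflavone A4 whichever phenol closes, and the chelation-controlled C5 demethylation of step 12 would convert A4 into 20.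

In its favour: the hidden symmetry is used in full, A1 has only one kind of reactive position, the dione A3 holds the whole carbon skeleton after a single bond-forming step, and no organometallic or boron chemistry is needed.

Against it: A2 readily forms ketene-derived by-products. On the way to A3 the mono-acylated β-keto acid chloride can close onto its own ortho benzyloxy group, with Lewis-acid debenzylation, to give a 4-hydroxycoumarin. SnCl4 may also cleave the benzyl or ortho methyl ethers, and both new ketones of A3 are doubly ortho-substituted.

Comparison: on step economy it is clearly the better plan (about five steps against twelve). On the ring B ortho oxygens it is also better, since the OH/OMe difference in A4 follows from the cyclization itself. The final demethylation is the same operation and so an equal. Mechanistically the formation of A3 rests on one capricious bis-acylation, while the chosen plan spreads its risk and does not depend on rings A and B sharing an arene.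

Alternative 2: The cut is at C7–C8 and C5–C6, so ring A is built on a preformed pyranone that already carries ring B. In the forward key step methyl 6-[6-(benzyloxy)-2,3,4-trimethoxyphenyl]-2-methyl-4-oxo-4H-pyran-3-carboxylate A5 would be deprotonated at its methyl group, the future C8, by excess LiN(iPr)2 and acylated by methyl methoxyacetate A6 to form C7–C8. The dianion of the new ketone would then attack the ester carbon through the methoxy-bearing carbon in a Dieckmann-type closure (C5–C6), and enolization would give 6'-benzyloxy-5,7-dihydroxy-6,2',3',4'-tetramethoxyflavone A7 directly. Methylation of the non-chelated C7 hydroxyl of A7 and hydrogenolysis of the benzyl ether would finish.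

In its favour: in A7 the C5 hydroxyl arrives free and chelated, so no late demethylation is needed, which is better than the chosen plan. The C6 methoxy group is placed unambiguously, and two steps follow the key step against four.

Against it: A5 is itself a multistep target with a hindered aryl group. The key step is polyanion chemistry in which the base or the enolates can open the pyranone at C2 or C6, A6 can self-condense, and the α-oxygenated carbanion that must close the ring to A7 is a poor nucleophile.

Comparison: it treats ring A better and ring B no better (bought as an arene, as in Alternative 1). Its mechanism is an anionic cascade, against a pericyclic step, and neither has been tried on these substrates. In step count the way through A7 is about equal to the chosen plan or somewhat shorter.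

Alternative 3: The cut is at C5'–C6'. Ring B would come from 2-[2,3-dimethoxy-3-(1-methoxyethenyl)-4-oxocyclobut-1-en-1-yl]-5,6,7-trimethoxy-4H-chromen-4-one A8, prepared from a squaric ester by replacing one alkoxy group with a chromon-2-yl group, adding CH2=C(OMe)Li to the more ketone-like carbonyl and methylating the tertiary alkoxide. In the forward key step heating A8 in toluene would open the four-membered ring to a dienylketene, six-electron electrocyclization would form C5'–C6', and tautomerization would give 6'-hydroxy-5,6,7,2',3',4'-hexamethoxyflavone A9 with its 6'-hydroxyl free. The compound A9 has the same structure as A4, so only the C5 demethylation of step 12 separates A9 from 20.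

In its favour: every ring B oxygen is placed by the connectivity of A8, the ketene carbon becomes the free C6' hydroxyl of A9 while C2' is already a methyl ether, and the step is neutral and unimolecular. On regiochemical security and on differentiation of the ortho oxygens it is better than the chosen plan, and only one step follows the key step.

Against it: A8 needs a chromon-2-yl nucleophile and then a hard vinyllithium that must select a cyclobutenedione carbonyl over the chromone carbonyl and its acceptor C2. A8 is also a strained, acid-labile enol ether.

Comparison: the way through A9 is shorter (about seven steps) and pericyclic like the chosen plan, and therefore its equal in mechanistic type. Its risk lies in organometallic additions in the presence of the chromone, which the chosen plan avoids after ring C is formed.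

Key step: step 8

Assumption: diene 13 is drawn as the (1Z,3Z) isomer expected from kinetic enolization; its geometry does not reach 16, because both sp3 carbons of adduct 14 become sp2.

Remark: the key step balances as 9 + 13 + H2O = 16 + MeOH + Me3SiOH, and the mapping of the diene and alkyne carbons onto ring B agrees with the substitution pattern of 16.

Remark: boron is introduced with the borate ester 7 and not with a B–H reagent, which keeps a hydride source away from the chromone carbonyl and the acceptor alkyne.

## Route

Step 1
Reactants: 1 3,4,5-trimethoxyphenol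
Product: 2 1-(6-hydroxy-2,3,4-trimethoxyphenyl)ethan-1-one
Conditions: AcOH, BF3·OEt2, 85 °C; aq. NaOAc
Reagents that add atoms: acetic acid, CC(=O)O
Why: Friedel–Crafts C-acylation of an electron-rich phenol (by way of the aryl acetate and a Fries-type shift); the two ortho positions of 1 are equivalent and the para position is blocked, and the product is held as its unreactive difluoroboron chelate until hydrolysis, which prevents a second acylation.

Step 2
Reactants: 2 1-(6-hydroxy-2,3,4-trimethoxyphenyl)ethan-1-one; 3 ethyl 3-(trimethylsilyl)prop-2-ynoate
Product: 4 1-(6-hydroxy-2,3,4-trimethoxyphenyl)-5-(trimethylsilyl)pent-4-yne-1,3-dione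
Conditions: LiN(SiMe3)2 (3.2 equiv), THF, −78 °C; 3, −78 → −20 °C; 1 M HCl
Reagents that add atoms: none
Why: Crossed Claisen condensation: the lithium dianion of 2 (phenoxide and ketone enolate) attacks the ester carbonyl of 3, the C-silyl group shielding the alkyne terminus from conjugate addition, and the product is held as its chelated diketonate (hence the third equivalent of base) until the acid quench.

Step 3
Reactants: 4 1-(6-hydroxy-2,3,4-trimethoxyphenyl)-5-(trimethylsilyl)pent-4-yne-1,3-dione
Product: 5 5,6,7-trimethoxy-2-[(trimethylsilyl)ethynyl]-4H-chromen-4-one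
Conditions: p-TsOH·H2O (10 mol%), toluene, 4 Å MS, 50 °C
Reagents that add atoms: none
Why: Acid-catalysed cyclodehydration of an ortho-hydroxyaryl 1,3-diketone, the closing stage of the Baker–Venkataraman flavone synthesis: the phenol adds to the more electrophilic alkynyl ketone (6-exo-trig hemiketal) and loss of water gives the pyranone; the bulky silyl group on the alkyne terminus disfavours the rival 6-endo-dig attack of the enol oxygen, and the Si–C(sp) bond is stable to Brønsted acid.

Step 4
Reactants: 5 5,6,7-trimethoxy-2-[(trimethylsilyl)ethynyl]-4H-chromen-4-one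
Product: 6 2-ethynyl-5,6,7-trimethoxy-4H-chromen-4-one
Conditions: Bu4NF, AcOH, THF, −20 → 0 °C
Reagents that add atoms: none
Why: Fluoride-induced protodesilylation of an alkynylsilane; the acetic acid buffer protonates the acetylide at once and keeps basic species from adding to the acceptor alkyne or opening the pyranone.

Step 5
Reactants: 6 2-ethynyl-5,6,7-trimethoxy-4H-chromen-4-one; 7 2-isopropoxy-4,4,5,5-tetramethyl-1,3,2-dioxaborolane
Product: 9 5,6,7-trimethoxy-2-[(4,4,5,5-tetramethyl-1,3,2-dioxaborolan-2-yl)ethynyl]-4H-chromen-4-one, via lithium alkynyl(isopropoxy)borate 8 (not isolated)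
Conditions: LiN(SiMe3)2 (1.05 equiv), THF, −78 °C; 7; HCl (2 M in Et2O, 1.05 equiv), −78 °C → rt; filtration under Ar
Reagents that add atoms: none
Why: Deprotonation of the acidic, acceptor-substituted terminal alkyne by a hindered amide base, addition of the acetylide to borate 7 to give ate complex 8, and removal of isopropoxide with anhydrous HCl (the standard acetylide route to 1-alkynyl pinacol boronates); low temperature protects the chromone and the non-aqueous isolation avoids protodeboronation.

Step 6
Reactants: 10 methyl 4-methoxy-3-oxobutanoate
Product: 12 methyl (2E)-3,4-dimethoxybut-2-enoate, via dimethyl ketal 11 (not isolated)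
Conditions: HC(OMe)3 (1.5 equiv), H2SO4 (cat.), rt; then p-TsOH (cat.), 140 °C, distillation
Reagents that add atoms: trimethyl orthoformate, COC(OC)OC
Why: Acid-catalysed ketalization by the orthoformate and thermal loss of methanol toward the ester give the conjugated β-methoxy enoate; the (E) isomer, with the methoxy group trans to the ester, is the thermodynamic product as for simple acetoacetates.

Step 7
Reactants: 12 methyl (2E)-3,4-dimethoxybut-2-enoate
Product: 13 (1Z,3Z)-1,3,4-trimethoxy-1-[(trimethylsilyl)oxy]buta-1,3-diene
Conditions: LiN(iPr)2, THF, −78 °C; Me3SiCl, −78 °C → rt; pentane, filtration, bulb-to-bulb distillation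
Reagents that add atoms: chlorotrimethylsilane, C[Si](C)(C)Cl
Why: Kinetic γ-deprotonation of the β-alkoxy enoate (the CH2OMe group lies cis to the ester in the (E) isomer, within reach of the ester-bound amide) gives the extended dienolate, which Me3SiCl silylates on oxygen to the vinylketene acetal; the C4 methoxy group takes the outward position, as an s-cis diene requires.

Step 8
Reactants: 9 5,6,7-trimethoxy-2-[(4,4,5,5-tetramethyl-1,3,2-dioxaborolan-2-yl)ethynyl]-4H-chromen-4-one; 13 (1Z,3Z)-1,3,4-trimethoxy-1-[(trimethylsilyl)oxy]buta-1,3-diene
Product: 16 6'-hydroxy-5,6,7,3',4'-pentamethoxy-2'-(4,4,5,5-tetramethyl-1,3,2-dioxaborolan-2-yl)flavone, via cyclohexa-1,4-diene cycloadduct 14 (not isolated), via aryl trimethylsilyl ether 15 (not isolated)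
Conditions: 13 (2.5 equiv), toluene, 110 °C, sealed tube; then aq. citric acid, THF, rt
Reagents that add atoms: none
Why: Thermal normal-electron-demand Diels–Alder reaction of an electron-rich mixed methyl silyl vinylketene acetal with an acceptor-substituted alkyne, followed by aromatization; the closest known reactions are the phenol-forming cycloadditions of 1-alkoxy-1-silyloxybutadienes with acetylenic esters and ketones and the cycloadditions of alkynylboronates that deliver arylboronates. The largest HOMO coefficient of 13 lies on the CH(OMe) terminus and the largest LUMO coefficient of 9 on the boron-bearing alkyne carbon, the remote position of the O=C4–C3=C2–C≡C acceptor chain, so the C2'–C3' bond leads and the ketene acetal carbon follows on to the chromone-bearing alkyne carbon (C1'–C6') in a concerted but asynchronous suprafacial [4+2] closure that forms ring B as a six-membered carbocycle. Adduct 14 has two sp3 carbons, the mixed ketal carbon C6' and C3' (H, OMe); both become sp2, so no stereocentre has to be set. Aromatization takes the C3' hydrogen and one oxygen group from C6' in a 1,4-elimination; the methoxy group leaves (the Si–O bond is not ionized under neutral thermal conditions, and C6' has no hydrogen that would let the C3' methoxy group go), which gives silyl ether 15 and, with mild aqueous acid, phenol 16. The step needs regioselectivity, secured by the chromone being a much stronger π-acceptor than the dioxaborolane, whose boron p orbital is largely filled by its two oxygens, and chemoselectivity for the alkyne over the chromone C2=C3 bond, secured by C2 being fully substituted and part of a vinylogous ester. Excess 13 also consumes the methanol set free, which protects the C(sp)–B bond of unreacted 9.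

Step 9
Reactants: 16 6'-hydroxy-5,6,7,3',4'-pentamethoxy-2'-(4,4,5,5-tetramethyl-1,3,2-dioxaborolan-2-yl)flavone
Product: 17 6'-(benzyloxy)-5,6,7,3',4'-pentamethoxy-2'-(4,4,5,5-tetramethyl-1,3,2-dioxaborolan-2-yl)flavone
Conditions: BnBr, K2CO3, DMF, rt
Reagents that add atoms: benzyl bromide, BrCc1ccccc1
Why: Williamson ether synthesis at the only acidic site; anhydrous carbonate in DMF leaves the pinacol boronate and the pyranone untouched.

Step 10
Reactants: 17 6'-(benzyloxy)-5,6,7,3',4'-pentamethoxy-2'-(4,4,5,5-tetramethyl-1,3,2-dioxaborolan-2-yl)flavone
Product: 18 6'-(benzyloxy)-2'-hydroxy-5,6,7,3',4'-pentamethoxyflavone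
Conditions: NaBO3·4H2O, THF/H2O (1:1), rt
Reagents that add atoms: sodium perborate tetrahydrate, [Na+].[O-]OB=O.O.O.O.O
Why: Oxidation of an arylboronate by peroxide: the peroxoborate undergoes 1,2-migration of the aryl group from boron to oxygen at the same ring carbon, and hydrolysis gives the phenol; perborate is weakly basic and works at room temperature, which suits the pyranone and the benzyl ether.

Step 11
Reactants: 18 6'-(benzyloxy)-2'-hydroxy-5,6,7,3',4'-pentamethoxyflavone
Product: 19 6'-(benzyloxy)-5,6,7,2',3',4'-hexamethoxyflavone
Conditions: MeI, K2CO3, DMF, 40 °C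
Reagents that add atoms: iodomethane, CI
Why: Williamson O-methylation of the only free hydroxyl; the flanked C2' phenoxide is hindered but iodomethane is small, and no other site can be alkylated.

Step 12
Reactants: 19 6'-(benzyloxy)-5,6,7,2',3',4'-hexamethoxyflavone
Product: 20 5,6'-dihydroxy-6,7,2',3',4'-pentamethoxyflavone
Conditions: BCl3 (1 M in CH2Cl2, 3 equiv), C6HMe5, CH2Cl2, −78 → 0 °C; MeOH, aq. NaHCO3
Reagents that add atoms: none
Why: Lewis-acid ether cleavage: BCl3 removes the aryl benzyl ether at low temperature (the benzyl cation is trapped by pentamethylbenzene and not by the electron-rich ring B) and, through a six-membered chelate with the C4 carbonyl, cleaves only the peri C5 methyl ether; the five other methoxy groups have no chelating neighbour and survive at or below 0 °C.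

## Compound list

1 | 3,4,5-trimethoxyphenol | COc1cc(O)cc(OC)c1OC | starting material
2 | 1-(6-hydroxy-2,3,4-trimethoxyphenyl)ethan-1-one | CC(=O)c1c(O)cc(OC)c(OC)c1OC | intermediate
3 | ethyl 3-(trimethylsilyl)prop-2-ynoate | CCOC(=O)C#C[Si](C)(C)C | starting material
4 | 1-(6-hydroxy-2,3,4-trimethoxyphenyl)-5-(trimethylsilyl)pent-4-yne-1,3-dione (drawn as the diketo tautomer) | COc1cc(O)c(C(=O)CC(=O)C#C[Si](C)(C)C)c(OC)c1OC | intermediate
5 | 5,6,7-trimethoxy-2-[(trimethylsilyl)ethynyl]-4H-chromen-4-one | COc1cc2oc(C#C[Si](C)(C)C)cc(=O)c2c(OC)c1OC | intermediate
6 | 2-ethynyl-5,6,7-trimethoxy-4H-chromen-4-one | COc1cc2oc(C#C)cc(=O)c2c(OC)c1OC | intermediate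
7 | 2-isopropoxy-4,4,5,5-tetramethyl-1,3,2-dioxaborolane | CC(C)OB1OC(C)(C)C(C)(C)O1 | starting material
8 | lithium isopropoxy(pinacolato)[(5,6,7-trimethoxy-4-oxo-4H-chromen-2-yl)ethynyl]borate | [Li+].CC(C)O[B-]1(C#Cc2cc(=O)c3c(OC)c(OC)c(OC)cc3o2)OC(C)(C)C(C)(C)O1 | intermediate
9 | 5,6,7-trimethoxy-2-[(4,4,5,5-tetramethyl-1,3,2-dioxaborolan-2-yl)ethynyl]-4H-chromen-4-one | COc1cc2oc(C#CB3OC(C)(C)C(C)(C)O3)cc(=O)c2c(OC)c1OC | intermediate
10 | methyl 4-methoxy-3-oxobutanoate | COCC(=O)CC(=O)OC | starting material
11 | methyl 3,3,4-trimethoxybutanoate | COCC(OC)(OC)CC(=O)OC | intermediate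
12 | methyl (2E)-3,4-dimethoxybut-2-enoate | COC/C(OC)=C\C(=O)OC | intermediate
13 | (1Z,3Z)-1,3,4-trimethoxy-1-[(trimethylsilyl)oxy]buta-1,3-diene | CO/C=C(OC)/C=C(/OC)O[Si](C)(C)C | intermediate
14 | 5,6,7-trimethoxy-2-[3,4,6-trimethoxy-2-(4,4,5,5-tetramethyl-1,3,2-dioxaborolan-2-yl)-6-[(trimethylsilyl)oxy]cyclohexa-1,4-dien-1-yl]-4H-chromen-4-one (racemic) | COC1C(OC)=CC(OC)(O[Si](C)(C)C)C(c2cc(=O)c3c(OC)c(OC)c(OC)cc3o2)=C1B1OC(C)(C)C(C)(C)O1 | intermediate
15 | 5,6,7,3',4'-pentamethoxy-2'-(4,4,5,5-tetramethyl-1,3,2-dioxaborolan-2-yl)-6'-[(trimethylsilyl)oxy]flavone | COc1cc(O[Si](C)(C)C)c(-c2cc(=O)c3c(OC)c(OC)c(OC)cc3o2)c(B2OC(C)(C)C(C)(C)O2)c1OC | intermediate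
16 | 6'-hydroxy-5,6,7,3',4'-pentamethoxy-2'-(4,4,5,5-tetramethyl-1,3,2-dioxaborolan-2-yl)flavone | COc1cc(O)c(-c2cc(=O)c3c(OC)c(OC)c(OC)cc3o2)c(B2OC(C)(C)C(C)(C)O2)c1OC | intermediate
17 | 6'-(benzyloxy)-5,6,7,3',4'-pentamethoxy-2'-(4,4,5,5-tetramethyl-1,3,2-dioxaborolan-2-yl)flavone | COc1cc(OCc2ccccc2)c(-c2cc(=O)c3c(OC)c(OC)c(OC)cc3o2)c(B2OC(C)(C)C(C)(C)O2)c1OC | intermediate
18 | 6'-(benzyloxy)-2'-hydroxy-5,6,7,3',4'-pentamethoxyflavone | COc1cc(OCc2ccccc2)c(-c2cc(=O)c3c(OC)c(OC)c(OC)cc3o2)c(O)c1OC | intermediate
19 | 6'-(benzyloxy)-5,6,7,2',3',4'-hexamethoxyflavone | COc1cc(OCc2ccccc2)c(-c2cc(=O)c3c(OC)c(OC)c(OC)cc3o2)c(OC)c1OC | intermediate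
20 | 5,6'-dihydroxy-6,7,2',3',4'-pentamethoxyflavone | COc1cc(O)c(-c2cc(=O)c3c(O)c(OC)c(OC)cc3o2)c(OC)c1OC | target

## Step count and least certain steps

Total: 12 steps. Longest linear sequence: 10 steps (steps 1–5 and 8–12); the diene branch (steps 6 and 7) joins at step 8.

**Step 8 (key step).** The cycloaddition joins two fully substituted carbons on each side and may be slow, so that the diene decomposes or undergoes O-to-C silyl migration before it reacts. Regioselectivity may erode if boron competes as acceptor. The methanol set free may cause protodeboronation of the alkynyl C–B bond, and loss of silanol instead of methanol would scramble the two ortho oxygens. The fallback gives up the construction of ring B and takes it from an arene. It sets out from 1 and 2 and returns at 19. Benzylation of 1 (BnBr, K2CO3) gives 5-(benzyloxy)-1,2,3-trimethoxybenzene F1. Vilsmeier–Haack formylation (POCl3, DMF) at one of its two equivalent ortho positions gives 6-(benzyloxy)-2,3,4-trimethoxybenzaldehyde F2. Claisen–Schmidt condensation with 2 (KOH, EtOH) gives (2E)-3-[6-(benzyloxy)-2,3,4-trimethoxyphenyl]-1-(6-hydroxy-2,3,4-trimethoxyphenyl)prop-2-en-1-one F3, and oxidative cyclization (I2 cat., DMSO, 120 °C) should give 19.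

**Step 3.** The enol oxygen may close onto the alkyne (6-endo-dig) to a 4-pyranone in competition with closure through the phenol, and the acceptor alkyne may be hydrated; conjugate addition or desilylation in step 2 would feed the same problem. The fallback attaches the alkyne to a finished chromone. It sets out from 2 and returns at 5, bypassing steps 2 and 3. Condensation of 2 with dimethylformamide dimethyl acetal gives (2E)-3-(dimethylamino)-1-(6-hydroxy-2,3,4-trimethoxyphenyl)prop-2-en-1-one F4, and acid (HCl, CH2Cl2) closes it to 5,6,7-trimethoxy-4H-chromen-4-one F5. Zincation at C2 with (C9H18N)ZnCl·LiCl (the chlorozinc amide of 2,2,6,6-tetramethylpiperidine) and quenching with I2 gives 2-iodo-5,6,7-trimethoxy-4H-chromen-4-one F6. Sonogashira coupling with ethynyltrimethylsilane (PdCl2(PPh3)2, CuI, iPr2NEt) should give 5.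

**Step 5.** The acetylide or the amide base may add to the acceptor alkyne of a second molecule (oligomerization), the silazane may consume the HCl needed to break the ate complex, and the C(sp)–B bond may be lost by protodeboronation during isolation. The fallback brings boron in as a preformed, bench-stable tetracoordinate unit. It sets out from 2, goes through 2-iodo-5,6,7-trimethoxy-4H-chromen-4-one F6 as above, and returns at 18. Sonogashira coupling of F6 with ethynylboronic acid N-methyliminodiacetate gives 6-methyl-2-[(5,6,7-trimethoxy-4-oxo-4H-chromen-2-yl)ethynyl]-1,3,6,2-dioxazaborocane-4,8-dione F7, whose boron has no vacant orbital to oppose the chromone. Cycloaddition with 13 (MeCN, 100 °C; aqueous citric acid) gives 6'-hydroxy-5,6,7,3',4'-pentamethoxy-2'-(6-methyl-4,8-dioxo-1,3,6,2-dioxazaborocan-2-yl)flavone F8. Benzylation (BnBr, K2CO3, DMF) gives 6'-(benzyloxy)-5,6,7,3',4'-pentamethoxy-2'-(6-methyl-4,8-dioxo-1,3,6,2-dioxazaborocan-2-yl)flavone F9. Hydrolysis and oxidation in one flask (aq. NaOH, THF; H2O2, 0 °C) should give 18.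

**Step 12.** Dealkylation may go too far (the C6 methoxy group next to the boron-bound C5 oxygen, or the central C3' methoxy group), debenzylation may be incomplete, and the benzyl cation may alkylate C5' of ring B. The fallback separates the two deprotections. It sets out from 19 and returns at 20. Hydrogenolysis (H2, Pd/C, EtOAc) gives 6'-hydroxy-5,6,7,2',3',4'-hexamethoxyflavone F10 without any cationic benzyl species, and AlCl3 in MeCN at room temperature, a milder chelation-selective reagent, should remove only the C5 methyl group to give 20.

## Further compounds

F1 | step 8 | 5-(benzyloxy)-1,2,3-trimethoxybenzene | COc1cc(OCc2ccccc2)cc(OC)c1OC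
F2 | step 8 | 6-(benzyloxy)-2,3,4-trimethoxybenzaldehyde | COc1cc(OCc2ccccc2)c(C=O)c(OC)c1OC
F3 | step 8 | (2E)-3-[6-(benzyloxy)-2,3,4-trimethoxyphenyl]-1-(6-hydroxy-2,3,4-trimethoxyphenyl)prop-2-en-1-one | COc1cc(OCc2ccccc2)c(/C=C/C(=O)c2c(O)cc(OC)c(OC)c2OC)c(OC)c1OC
F4 | step 3 | (2E)-3-(dimethylamino)-1-(6-hydroxy-2,3,4-trimethoxyphenyl)prop-2-en-1-one | CN(C)/C=C/C(=O)c1c(O)cc(OC)c(OC)c1OC
F5 | step 3 | 5,6,7-trimethoxy-4H-chromen-4-one | COc1cc2occc(=O)c2c(OC)c1OC
F6 | step 3 | 2-iodo-5,6,7-trimethoxy-4H-chromen-4-one | COc1cc2oc(I)cc(=O)c2c(OC)c1OC
F7 | step 5 | 6-methyl-2-[(5,6,7-trimethoxy-4-oxo-4H-chromen-2-yl)ethynyl]-1,3,6,2-dioxazaborocane-4,8-dione | C[N+]12CC(=O)O[B-]1(C#Cc1cc(=O)c3c(OC)c(OC)c(OC)cc3o1)OC(=O)C2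
F8 | step 5 | 6'-hydroxy-5,6,7,3',4'-pentamethoxy-2'-(6-methyl-4,8-dioxo-1,3,6,2-dioxazaborocan-2-yl)flavone | COc1cc(O)c(-c2cc(=O)c3c(OC)c(OC)c(OC)cc3o2)c([B-]23OC(=O)C[N+]2(C)CC(=O)O3)c1OC
F9 | step 5 | 6'-(benzyloxy)-5,6,7,3',4'-pentamethoxy-2'-(6-methyl-4,8-dioxo-1,3,6,2-dioxazaborocan-2-yl)flavone | COc1cc(OCc2ccccc2)c(-c2cc(=O)c3c(OC)c(OC)c(OC)cc3o2)c([B-]23OC(=O)C[N+]2(C)CC(=O)O3)c1OC
F10 | step 12 | 6'-hydroxy-5,6,7,2',3',4'-hexamethoxyflavone | COc1cc(O)c(-c2cc(=O)c3c(OC)c(OC)c(OC)cc3o2)c(OC)c1OC
A1 | alternative 1 | 5-(benzyloxy)-1,2,3-trimethoxybenzene | COc1cc(OCc2ccccc2)cc(OC)c1OC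
A2 | alternative 1 | malonyl dichloride | O=C(Cl)CC(=O)Cl
A3 | alternative 1 | 1,3-bis[6-(benzyloxy)-2,3,4-trimethoxyphenyl]propane-1,3-dione | COc1cc(OCc2ccccc2)c(C(=O)CC(=O)c2c(OCc3ccccc3)cc(OC)c(OC)c2OC)c(OC)c1OC
A4 | alternative 1 | 6'-hydroxy-5,6,7,2',3',4'-hexamethoxyflavone | COc1cc(O)c(-c2cc(=O)c3c(OC)c(OC)c(OC)cc3o2)c(OC)c1OC
A5 | alternative 2 | methyl 6-[6-(benzyloxy)-2,3,4-trimethoxyphenyl]-2-methyl-4-oxo-4H-pyran-3-carboxylate | COC(=O)c1c(C)oc(-c2c(OCc3ccccc3)cc(OC)c(OC)c2OC)cc1=O
A6 | alternative 2 | methyl methoxyacetate | COCC(=O)OC
A7 | alternative 2 | 6'-benzyloxy-5,7-dihydroxy-6,2',3',4'-tetramethoxyflavone | COc1cc(OCc2ccccc2)c(-c2cc(=O)c3c(O)c(OC)c(O)cc3o2)c(OC)c1OC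
A8 | alternative 3 | 2-[2,3-dimethoxy-3-(1-methoxyethenyl)-4-oxocyclobut-1-en-1-yl]-5,6,7-trimethoxy-4H-chromen-4-one (racemic) | COC(=C)C1(OC)C(=O)C(c2cc(=O)c3c(OC)c(OC)c(OC)cc3o2)=C1OC
A9 | alternative 3 | 6'-hydroxy-5,6,7,2',3',4'-hexamethoxyflavone | COc1cc(O)c(-c2cc(=O)c3c(OC)c(OC)c(OC)cc3o2)c(OC)c1OC
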